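**Plan**

- Retrosynthesis: cut the two O1–C2 bonds of the pyrans first (cyclodehydration), then the two C4a–C4 aryl–vinyl bonds (twofold Heck coupling with 2-methylbut-3-en-2-ol), and last the bond between the central CH2 and the carbonyl carbon on ring A (ester–ketone condensation). Ring A is the 4-oxygenated benzoyl ring; ring B is the resorcinol ring.
- Enabling feature: in each 2H-pyran, C4 is bonded to arene carbon C4a, ortho to the pyran oxygen on C8a. Each pyran is therefore an ortho-bromophenol unit plus a five-carbon allylic alcohol. Bromine on C5 of ring B, beside the non-chelated oxygen only, dictates the linear fusion.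
- Forward: MOM protection of bromoketone 1 and bromoester 4, Claisen condensation to dibromo diketone 6, double Heck coupling to 9, then one acid step that removes the MOM groups and closes both pyran rings.
- The Heck coupling is run on the MOM ethers, not the free phenols, because ortho-bromophenoxides are poor partners for oxidative addition.
- Stereochemistry: the target has no stereocentre. The E geometry set in the Heck step is lost when the allyl cations cyclise to the cis ring alkenes.

Key step: step 4

Assumption: the 1,3-diketones are drawn as diketo tautomers, although they should exist largely as chelated enols; this changes no step.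

**Step 1**
Reactants: 1 5-bromo-2,4-dihydroxyacetophenone
Product: 3 1-[5-bromo-2,4-bis(methoxymethoxy)phenyl]ethanone, via 4-mono-MOM ether 2 (not isolated)
Conditions: NaH (2.4 equiv), MOMCl (2.6 equiv), DMF, 0 °C → rt
Reagents that add atoms: chloromethyl methyl ether, COCCl
Why: Williamson-type O-alkylation of the sodium phenoxides by the α-chloro ether, in which the non-chelated 4-oxygen should react first (2) and the 2-oxygen, no longer hydrogen-bonded once deprotonated, follows.

**Step 2**
Reactants: 4 methyl 3-bromo-4-hydroxybenzoate
Product: 5 methyl 3-bromo-4-(methoxymethoxy)benzoate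
Conditions: NaH (1.2 equiv), MOMCl (1.3 equiv), DMF, 0 °C → rt
Reagents that add atoms: chloromethyl methyl ether, COCCl
Why: Williamson-type alkylation of an acidic phenoxide (para ester, ortho bromine) by chloromethyl methyl ether, under conditions that leave the methyl ester untouched.

**Step 3**
Reactants: 3 1-[5-bromo-2,4-bis(methoxymethoxy)phenyl]ethanone; 5 methyl 3-bromo-4-(methoxymethoxy)benzoate
Product: 6 1-[5-bromo-2,4-bis(methoxymethoxy)phenyl]-3-[3-bromo-4-(methoxymethoxy)phenyl]propane-1,3-dione
Conditions: LiN(SiMe3)2 (2.4 equiv), THF, −78 °C; then 5, −78 °C → rt; aq NH4Cl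
Reagents that add atoms: none
Why: Crossed Claisen (ester–ketone) condensation in which the preformed lithium enolate of 3 acylates the non-enolisable ester 5, and deprotonation of the 1,3-diketone by the second equivalent of base pulls the equilibrium forward; MOM ethers and aryl bromides tolerate the amide base.

**Step 4**
Reactants: 6 1-[5-bromo-2,4-bis(methoxymethoxy)phenyl]-3-[3-bromo-4-(methoxymethoxy)phenyl]propane-1,3-dione; 7 2-methylbut-3-en-2-ol (two molecules)
Product: 9 1-{5-[(E)-3-hydroxy-3-methylbut-1-enyl]-2,4-bis(methoxymethoxy)phenyl}-3-{3-[(E)-3-hydroxy-3-methylbut-1-enyl]-4-(methoxymethoxy)phenyl}propane-1,3-dione, via mono-coupled bromide 8 (not isolated)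
Conditions: Pd(OAc)2 (10 mol %), P(o-tol)3 (30 mol %), Et3N (6 equiv), 7 (6 equiv), DMF, 100 °C, sealed tube
Reagents that add atoms: none
Why: Twofold Mizoroki–Heck reaction: zerovalent palladium generated from Pd(OAc)2 and P(o-tol)3 inserts into a C–Br bond, the aryl-palladium bromide adds syn across alkene 7 with the aryl group going to the terminal carbon, and syn β-hydride elimination, possible only toward the benzylic carbon because the carbinol carbon is quaternary, releases the E-styrenyl tertiary alcohol while Et3N takes up HBr and returns the catalyst. The closest known reaction type is the Heck coupling of ortho-alkoxy aryl bromides with 2-methylbut-3-en-2-ol. The less electron-rich ring A bromide should react first to give 8, and the ring B bromide, flanked by ortho and para ether oxygens, should follow at 100 °C under an excess of the alkene. No ring closes and no stereocentre forms; only the two C4a–C4 bonds are made, and the E geometry follows from the syn insertion and syn elimination sequence. The selectivity needed is aryl delivery to the terminal alkene carbon and complete twofold conversion: the steric bias of the 1,1-disubstituted carbinol carbon secures the first, and the MOM ethers support the second by keeping the arenes out of the electron-rich, palladium-binding phenoxide form. Bromine at C5 of ring B, beside the 4-oxygen only, is what later forces the pyran on that ring to fuse in the linear sense.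

**Step 5**
Reactants: 9 1-{5-[(E)-3-hydroxy-3-methylbut-1-enyl]-2,4-bis(methoxymethoxy)phenyl}-3-{3-[(E)-3-hydroxy-3-methylbut-1-enyl]-4-(methoxymethoxy)phenyl}propane-1,3-dione
Product: 11 glyinflanin D [1-(7-hydroxy-2,2-dimethyl-2H-chromen-6-yl)-3-(2,2-dimethyl-2H-chromen-6-yl)propane-1,3-dione], via triphenol diol 10 (not isolated)
Conditions: HCl (about 1 M) in MeOH, THF co-solvent, rt → 40 °C
Reagents that add atoms: none
Why: Acid-catalysed acetal exchange passes the three MOM groups to methanol and frees the phenols (10), and protonation of each tertiary allylic alcohol with loss of water gives an allyl cation (a protonated ortho-quinone methide) that the neighbouring phenol captures in an oxa-6π ring closure to the 2,2-dimethyl-2H-chromene, a classical cyclodehydration; the chelated hydroxyl on ring B has no such partner and stays free.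

**Compound list**

1 | 5-bromo-2,4-dihydroxyacetophenone | CC(=O)c1cc(Br)c(O)cc1O | starting material
2 | 1-[5-bromo-2-hydroxy-4-(methoxymethoxy)phenyl]ethanone | CC(=O)c1cc(Br)c(OCOC)cc1O | intermediate
3 | 1-[5-bromo-2,4-bis(methoxymethoxy)phenyl]ethanone | CC(=O)c1cc(Br)c(OCOC)cc1OCOC | intermediate
4 | methyl 3-bromo-4-hydroxybenzoate | COC(=O)c1ccc(O)c(Br)c1 | starting material
5 | methyl 3-bromo-4-(methoxymethoxy)benzoate | COC(=O)c1ccc(OCOC)c(Br)c1 | intermediate
6 | 1-[5-bromo-2,4-bis(methoxymethoxy)phenyl]-3-[3-bromo-4-(methoxymethoxy)phenyl]propane-1,3-dione | COCOc1cc(OCOC)c(Br)cc1C(=O)CC(=O)c1ccc(OCOC)c(Br)c1 | intermediate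
7 | 2-methylbut-3-en-2-ol | C=CC(C)(C)O | starting material
8 | 1-[5-bromo-2,4-bis(methoxymethoxy)phenyl]-3-{3-[(E)-3-hydroxy-3-methylbut-1-enyl]-4-(methoxymethoxy)phenyl}propane-1,3-dione | COCOc1cc(OCOC)c(Br)cc1C(=O)CC(=O)c1ccc(OCOC)c(/C=C/C(C)(C)O)c1 | intermediate
9 | 1-{5-[(E)-3-hydroxy-3-methylbut-1-enyl]-2,4-bis(methoxymethoxy)phenyl}-3-{3-[(E)-3-hydroxy-3-methylbut-1-enyl]-4-(methoxymethoxy)phenyl}propane-1,3-dione | COCOc1cc(OCOC)c(/C=C/C(C)(C)O)cc1C(=O)CC(=O)c1ccc(OCOC)c(/C=C/C(C)(C)O)c1 | intermediate
10 | 1-{2,4-dihydroxy-5-[(E)-3-hydroxy-3-methylbut-1-enyl]phenyl}-3-{4-hydroxy-3-[(E)-3-hydroxy-3-methylbut-1-enyl]phenyl}propane-1,3-dione | CC(C)(O)/C=C/c1cc(C(=O)CC(=O)c2cc(/C=C/C(C)(C)O)c(O)cc2O)ccc1O | intermediate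
11 | glyinflanin D, 1-(7-hydroxy-2,2-dimethyl-2H-chromen-6-yl)-3-(2,2-dimethyl-2H-chromen-6-yl)propane-1,3-dione | CC1(C)C=Cc2cc(C(=O)CC(=O)c3cc4c(cc3O)OC(C)(C)C=C4)ccc2O1 | target

**Step count**

Total: 5 steps. Longest linear sequence: 4 steps (steps 1, 3, 4, 5).

**Steps most likely to fail**

Step 4. The second oxidative addition, at the electron-rich ring B bromide, may stall at the mono-coupled stage, and the diketonate may tie up palladium or reductive debromination may compete. The fallback makes the same two bonds by a twofold Suzuki–Miyaura coupling and sets out from 6. Commercial 2-methylbut-3-yn-2-ol would be borylated (B2pin2, CuCl, Xantphos, catalytic NaOt-Bu, MeOH, THF) to (E)-2-methyl-4-(4,4,5,5-tetramethyl-1,3,2-dioxaborolan-2-yl)but-3-en-2-ol F1. Coupling 6 with 2.5 equivalents of it (Pd(dppf)Cl2, K3PO4, dioxane–water, 80 °C) would come back to the route at 9.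

Step 5. Once the chelated hydroxyl is free, cyclodehydration of the 2-hydroxyaryl 1,3-diketone toward a flavone may compete, and addition of methanol to the allyl cations or to the new ring alkenes may outrun pyran closure. The fallback separates deprotection from ring closure and sets out from 6. The three MOM ethers would be removed first (HCl in MeOH, room temperature), while no allylic alcohol is present, to give 1-(5-bromo-2,4-dihydroxyphenyl)-3-(3-bromo-4-hydroxyphenyl)propane-1,3-dione F2. Twofold Heck coupling of this with 7 (Pd(OAc)2, P(o-tol)3, excess Et3N, DMF, 100 °C) would give triphenol diol 10 as an isolated compound. Catalytic pyridinium p-toluenesulfonate in toluene at 60 °C, with no methanol and no strong acid, would then close both pyrans and come back at 11.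

Step 3. Acyl transfer from the electron-rich, ortho-substituted ester to the enolate may be slow, so that proton exchange and self-condensation of the ketone take over. The fallback replaces the condensation by an aldol addition and oxidation and sets out from 5 and 3. Ester 5 would be reduced (i-Bu2AlH, CH2Cl2, −78 → 0 °C) to [3-bromo-4-(methoxymethoxy)phenyl]methanol F3 and oxidised (MnO2, CH2Cl2) to 3-bromo-4-(methoxymethoxy)benzaldehyde F4. The lithium enolate of 3 (LiN(i-Pr)2, THF, −78 °C) would add to the aldehyde to give racemic 1-[5-bromo-2,4-bis(methoxymethoxy)phenyl]-3-[3-bromo-4-(methoxymethoxy)phenyl]-3-hydroxypropan-1-one F5. Dess–Martin periodinane (NaHCO3, CH2Cl2) would oxidise it and come back to the route at 6.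

**Further compounds**

F1 | step 4 | (E)-2-methyl-4-(4,4,5,5-tetramethyl-1,3,2-dioxaborolan-2-yl)but-3-en-2-ol | CC(C)(O)/C=C/B1OC(C)(C)C(C)(C)O1
F2 | step 5 | 1-(5-bromo-2,4-dihydroxyphenyl)-3-(3-bromo-4-hydroxyphenyl)propane-1,3-dione | O=C(CC(=O)c1cc(Br)c(O)cc1O)c1ccc(O)c(Br)c1
F3 | step 3 | [3-bromo-4-(methoxymethoxy)phenyl]methanol | OCc1ccc(OCOC)c(Br)c1
F4 | step 3 | 3-bromo-4-(methoxymethoxy)benzaldehyde | O=Cc1ccc(OCOC)c(Br)c1
F5 | step 3 | 1-[5-bromo-2,4-bis(methoxymethoxy)phenyl]-3-[3-bromo-4-(methoxymethoxy)phenyl]-3-hydroxypropan-1-one (racemic) | COCOc1cc(OCOC)c(Br)cc1C(=O)CC(O)c1ccc(OCOC)c(Br)c1
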